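**Retrosynthetic overview**
- Target ⇒ daucene triol: both angelates go on last by mixed-anhydride acylation; the tertiary C4–OH stays free.
- Seven-membered ring (formed second): C8=C9 by ring-closing metathesis of a C10 vinyl carbinol with a C6 methallyl ketone; the C6 carbinol comes from C4–OH-directed hydride delivery.
- C6–C7: methallyl Grignard on a Weinreb amide obtained by opening a cyclopentane-fused β-lactone.
- Five-membered ring (formed first, key step): the NHC-generated homoenolate of a β,β-disubstituted enal attacks the β-carbon of isopropyl vinyl ketone (C1–C2, two acceptor carbons joined), then aldol (C5–C4) and β-lactonisation set C1, C5 and C4 in one operation.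
- Enal: from ethyl 3-methyl-4-oxocrotonate by catalytic asymmetric vinylation (sets C10), silylation, reduction and oxidation.

Assumption: names use daucane numbering (C1 = ring-fusion C–CH3, C2, C3, C4 = C(OH)iPr, C5 = ring-fusion CH, C6 and C10 = ester carbinols, C8 = olefinic C–CH3); the SMILES is read as (1S,4R,5S,6S,10R) with two (Z)-2-methylbut-2-enoates; the five building blocks marked "starting material" in the list are taken as catalogue chemicals.

Step 1
Reactants: 1 ethyl (2E)-3-methyl-4-oxobut-2-enoate; 2 vinylmagnesium bromide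
Product: 3 ethyl (2E,4R)-4-hydroxy-3-methylhexa-2,5-dienoate
Conditions: 2 + ZnCl2 (0.5 equiv per 2), Et2O/1,4-dioxane, magnesium salts filtered off; (+)-DAIB (5 mol%), toluene, 0 °C; aq. NH4Cl
Reagents that add atoms: vinylmagnesium bromide (2), C=C[Mg]Br
Why: Amino-alcohol-catalysed enantioselective alkenylzinc addition to the aldehyde (ester untouched); (+)-DAIB delivers vinyl to the Re face, the mirror of the Si-face sense known for (−)-DAIB, which sets C10 as R.

Step 2
Reactants: 3 ethyl (2E,4R)-4-hydroxy-3-methylhexa-2,5-dienoate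
Product: 4 ethyl (2E,4R)-4-{[tert-butyl(dimethyl)silyl]oxy}-3-methylhexa-2,5-dienoate
Conditions: TBSCl, imidazole, DMF, rt
Reagents that add atoms: tert-butyldimethylsilyl chloride, CC(C)(C)[Si](C)(C)Cl
Why: Standard imidazole-assisted silylation of a secondary alcohol; it masks the C10 hydroxyl against oxidation and redox lactonisation in the carbene step, and no stereocentre is touched.

Step 3
Reactants: 4 ethyl (2E,4R)-4-{[tert-butyl(dimethyl)silyl]oxy}-3-methylhexa-2,5-dienoate
Product: 5 (2E,4R)-4-{[tert-butyl(dimethyl)silyl]oxy}-3-methylhexa-2,5-dien-1-ol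
Conditions: iBu2AlH (2.3 equiv), CH2Cl2, −78 °C; aq. potassium sodium tartrate
Reagents that add atoms: none
Why: 1,2-Reduction of the enoate by two hydride equivalents at low temperature; silyl ether and alkenes are inert and the E geometry is kept.

Step 4
Reactants: 5 (2E,4R)-4-{[tert-butyl(dimethyl)silyl]oxy}-3-methylhexa-2,5-dien-1-ol
Product: 6 (2E,4R)-4-{[tert-butyl(dimethyl)silyl]oxy}-3-methylhexa-2,5-dienal
Conditions: MnO2 (15 equiv), CH2Cl2, rt
Reagents that add atoms: none
Why: Chemoselective allylic alcohol oxidation on MnO2 without over-oxidation or E/Z scrambling; C10 carries no acidic hydrogen next to a carbonyl and is not epimerised.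

Step 5
Reactants: 6 (2E,4R)-4-{[tert-butyl(dimethyl)silyl]oxy}-3-methylhexa-2,5-dienal; 7 4-methylpent-1-en-3-one (isopropyl vinyl ketone)
Product: 10 (1R,2S,5R)-2-[(1R)-1-{[tert-butyl(dimethyl)silyl]oxy}prop-2-en-1-yl]-2-methyl-5-(propan-2-yl)-6-oxabicyclo[3.2.0]heptan-7-one, via azolium enolate 8 (not isolated), via acyl azolium aldolate 9 (not isolated)
Conditions: (5aS,10bR)-2-mesityl-5a,10b-dihydro-4H,6H-indeno[2,1-b][1,2,4]triazolo[4,3-d][1,4]oxazin-2-ium chloride (15 mol%), DBU (15 mol%), 4 Å MS, THF, rt, 7 (2 equiv) added by syringe pump over 6 h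
Reagents that add atoms: 4-methylpent-1-en-3-one (7), C=CC(=O)C(C)C
Why: Proposed new method: the carbene adds to the aldehyde of 6 to give a Breslow intermediate whose conjugated homoenolate is nucleophilic at the β-carbon (C1, normally an acceptor carbon) and attacks the unsubstituted β-carbon (C2) of 7; the azolium enolate 8 then closes onto the isopropyl ketone by a reversible intramolecular aldol and only the cis-aldolate 9 can acylate itself to the β-lactone, releasing the carbene. C1 is set by the chiral catalyst (enantiomer taken as the matched partner of C10, with attack anti to the silyloxy group), the acyl group at C5 settles trans to the bulkier C1 substituent, and C4 follows from the obligatory cis ring fusion. The closest known reaction type is the NHC-catalysed homoenolate annulation of β-monosubstituted enals with enones to cyclopentane-fused β-lactones (conjugate addition, aldol, lactonisation), here stretched to a β,β-disubstituted γ-silyloxy enal and a β-unsubstituted alkyl vinyl ketone.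

Step 6
Reactants: 10 (1R,2S,5R)-2-[(1R)-1-{[tert-butyl(dimethyl)silyl]oxy}prop-2-en-1-yl]-2-methyl-5-(propan-2-yl)-6-oxabicyclo[3.2.0]heptan-7-one
Product: 11 (1R,2S,5R)-2-[(1R)-1-{[tert-butyl(dimethyl)silyl]oxy}prop-2-en-1-yl]-5-hydroxy-N-methoxy-N,2-dimethyl-5-(propan-2-yl)cyclopentane-1-carboxamide
Conditions: MeNHOMe·HCl, AlMe3, CH2Cl2, 0 °C → rt; aq. potassium sodium tartrate
Reagents that add atoms: N,O-dimethylhydroxylamine hydrochloride, CNOC.Cl
Why: Weinreb aluminium-amide aminolysis of the strained β-lactone at the acyl carbon (the alkyl C–O carbon is tertiary), with retention at C4 and C5.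

Step 7
Reactants: 11 (1R,2S,5R)-2-[(1R)-1-{[tert-butyl(dimethyl)silyl]oxy}prop-2-en-1-yl]-5-hydroxy-N-methoxy-N,2-dimethyl-5-(propan-2-yl)cyclopentane-1-carboxamide; 12 (2-methylprop-2-en-1-yl)magnesium chloride
Product: 13 1-{(1R,2S,5R)-2-[(1R)-1-{[tert-butyl(dimethyl)silyl]oxy}prop-2-en-1-yl]-5-hydroxy-2-methyl-5-(propan-2-yl)cyclopentyl}-3-methylbut-3-en-1-one
Conditions: 12 (3.5 equiv), THF, −78 → −20 °C; AcOH/aq. NH4Cl quench at −78 °C
Reagents that add atoms: (2-methylprop-2-en-1-yl)magnesium chloride (12), CC(=C)C[Mg]Cl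
Why: Grignard addition to a Weinreb amide: the first equivalent deprotonates the C4 hydroxyl, the second adds and stays as the N-methoxy chelate until the cold acidic quench, so no tertiary alcohol forms and the β,γ-alkene is not conjugated; no stereocentre changes.

Step 8
Reactants: 13 1-{(1R,2S,5R)-2-[(1R)-1-{[tert-butyl(dimethyl)silyl]oxy}prop-2-en-1-yl]-5-hydroxy-2-methyl-5-(propan-2-yl)cyclopentyl}-3-methylbut-3-en-1-one
Product: 14 (1S,4R,5R,10R)-10-{[tert-butyl(dimethyl)silyl]oxy}-4-hydroxydauc-8-en-6-one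
Conditions: second-generation Grubbs catalyst RuCl2(=CHPh)(PCy3)(H2IMes) (10 mol%), 1,4-benzoquinone (20 mol%), toluene (2 mM), 80 °C, argon sparge
Reagents that add atoms: none
Why: Ring-closing metathesis of the vinyl and 1,1-disubstituted alkenes gives the trisubstituted cycloheptene, driven by loss of ethene; benzoquinone suppresses ruthenium hydride alkene migration; no stereocentre changes.

Step 9
Reactants: 14 (1S,4R,5R,10R)-10-{[tert-butyl(dimethyl)silyl]oxy}-4-hydroxydauc-8-en-6-one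
Product: 16 (1S,4R,5S,6S,10R)-dauc-8-ene-4,6,10-triol, via silyl ether diol 15 (not isolated)
Conditions: Me4NBH(OAc)3 (5 equiv), MeCN/AcOH (1:1), −30 → 0 °C; then 48% aq. HF, MeCN, 0 °C → rt
Reagents that add atoms: none
Why: Evans–Saksena hydroxyl-directed reduction: the C4–O–BH(OAc)2 species delivers hydride through a six-membered transition state to the β-face of the C6 ketone, the face on which the C4 oxygen lies, giving the 6α-alcohol (H-6 trans to H-5); aqueous HF then cleaves the silyl ether.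

Step 10
Reactants: 16 (1S,4R,5S,6S,10R)-dauc-8-ene-4,6,10-triol; 17 angelic acid [(2Z)-2-methylbut-2-enoic acid]
Product: 19 (1S,4R,5S,6S,10R)-4-hydroxydauc-8-ene-6,10-diyl bis[(2Z)-2-methylbut-2-enoate] (target; (3R,3aS,4S,8R,8aS)-3-hydroxy-6,8a-dimethyl-3-(propan-2-yl)-1,2,3,3a,4,5,8,8a-octahydroazulene-4,8-diyl bis[(2Z)-2-methylbut-2-enoate]), via 6-monoangelate 18 (not isolated)
Conditions: 17 (6 equiv), 2,4,6-trichlorobenzoyl chloride (6 equiv), Et3N, toluene, rt, 2 h; then 16, 80 °C, 36 h, no DMAP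
Reagents that add atoms: angelic acid (17), C/C=C(/C)C(=O)O
Why: Yamaguchi-type mixed-anhydride esterification without DMAP, the conditions that transfer angelates without Z-to-E isomerisation; the C6 hydroxyl reacts first, then the neopentylic C10 hydroxyl, and the tertiary C4 hydroxyl is not acylated; no stereocentre changes.

**Compound list**
1 | ethyl (2E)-3-methyl-4-oxobut-2-enoate | O=C/C(C)=C/C(=O)OCC | starting material
2 | vinylmagnesium bromide | C=C[Mg]Br | starting material
3 | ethyl (2E,4R)-4-hydroxy-3-methylhexa-2,5-dienoate | C=C[C@@H](O)/C(C)=C/C(=O)OCC | intermediate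
4 | ethyl (2E,4R)-4-{[tert-butyl(dimethyl)silyl]oxy}-3-methylhexa-2,5-dienoate | C=C[C@@H](O[Si](C)(C)C(C)(C)C)/C(C)=C/C(=O)OCC | intermediate
5 | (2E,4R)-4-{[tert-butyl(dimethyl)silyl]oxy}-3-methylhexa-2,5-dien-1-ol | C=C[C@@H](O[Si](C)(C)C(C)(C)C)/C(C)=C/CO | intermediate
6 | (2E,4R)-4-{[tert-butyl(dimethyl)silyl]oxy}-3-methylhexa-2,5-dienal | C=C[C@@H](O[Si](C)(C)C(C)(C)C)/C(C)=C/C=O | intermediate
7 | 4-methylpent-1-en-3-one (isopropyl vinyl ketone) | C=CC(=O)C(C)C | starting material
8 | azolium enolate, catalyst-bound Michael adduct with the C1–C2 bond formed (enolate geometry not defined) | Cc1cc(C)c(c(C)c1)-[n+]1c(C([O-])=C[C@](C)(CCC(=O)C(C)C)[C@H](O[Si](C)(C)C(C)(C)C)C=C)n2c(n1)CO[C@H]1Cc3ccccc3[C@H]12 | intermediate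
9 | acyl azolium aldolate, catalyst-bound cyclopentane with the C4–C5 bond formed | Cc1cc(C)c(c(C)c1)-[n+]1c(C(=O)[C@H]5[C@]([O-])(C(C)C)CC[C@]5(C)[C@H](O[Si](C)(C)C(C)(C)C)C=C)n2c(n1)CO[C@H]1Cc3ccccc3[C@H]12 | intermediate
10 | (1R,2S,5R)-2-[(1R)-1-{[tert-butyl(dimethyl)silyl]oxy}prop-2-en-1-yl]-2-methyl-5-(propan-2-yl)-6-oxabicyclo[3.2.0]heptan-7-one | C=C[C@@H](O[Si](C)(C)C(C)(C)C)[C@@]1(C)CC[C@]2(C(C)C)OC(=O)[C@H]12 | intermediate
11 | (1R,2S,5R)-2-[(1R)-1-{[tert-butyl(dimethyl)silyl]oxy}prop-2-en-1-yl]-5-hydroxy-N-methoxy-N,2-dimethyl-5-(propan-2-yl)cyclopentane-1-carboxamide | C=C[C@@H](O[Si](C)(C)C(C)(C)C)[C@@]1(C)CC[C@@](O)(C(C)C)[C@@H]1C(=O)N(C)OC | intermediate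
12 | (2-methylprop-2-en-1-yl)magnesium chloride | CC(=C)C[Mg]Cl | starting material
13 | 1-{(1R,2S,5R)-2-[(1R)-1-{[tert-butyl(dimethyl)silyl]oxy}prop-2-en-1-yl]-5-hydroxy-2-methyl-5-(propan-2-yl)cyclopentyl}-3-methylbut-3-en-1-one | C=C[C@@H](O[Si](C)(C)C(C)(C)C)[C@@]1(C)CC[C@@](O)(C(C)C)[C@@H]1C(=O)CC(C)=C | intermediate
14 | (1S,4R,5R,10R)-10-{[tert-butyl(dimethyl)silyl]oxy}-4-hydroxydauc-8-en-6-one | O=C1CC(C)=C[C@@H](O[Si](C)(C)C(C)(C)C)[C@@]2(C)CC[C@@](O)(C(C)C)[C@H]12 | intermediate
15 | (1S,4R,5S,6S,10R)-10-{[tert-butyl(dimethyl)silyl]oxy}dauc-8-ene-4,6-diol | O[C@H]1CC(C)=C[C@@H](O[Si](C)(C)C(C)(C)C)[C@@]2(C)CC[C@@](O)(C(C)C)[C@H]12 | intermediate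
16 | (1S,4R,5S,6S,10R)-dauc-8-ene-4,6,10-triol | O[C@H]1CC(C)=C[C@@H](O)[C@@]2(C)CC[C@@](O)(C(C)C)[C@H]12 | intermediate
17 | angelic acid, (2Z)-2-methylbut-2-enoic acid | C/C=C(/C)C(=O)O | starting material
18 | (1S,4R,5S,6S,10R)-4,10-dihydroxydauc-8-en-6-yl (2Z)-2-methylbut-2-enoate | C/C=C(/C)C(=O)O[C@H]1CC(C)=C[C@@H](O)[C@@]2(C)CC[C@@](O)(C(C)C)[C@H]12 | intermediate
19 | (1S,4R,5S,6S,10R)-4-hydroxydauc-8-ene-6,10-diyl bis[(2Z)-2-methylbut-2-enoate] | C/C=C(/C)C(=O)O[C@H]1CC(C)=C[C@@H](OC(=O)/C(C)=C\C)[C@@]2(C)CC[C@@](O)(C(C)C)[C@H]12 | target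

Total step count: 10. Longest linear sequence: 10 steps (from 1 to 19; all other partners are bought).

**Steps most likely to fail, with fallbacks**

Step 5 (key annulation). The Breslow intermediate may expel the γ-silyloxy group, or the fully substituted homoenolate carbon may not attack. The fallback makes the same C1–C2 bond with a stoichiometric homoenolate equivalent of the ketone partner and closes the ring in a separate event. It sets out from 6 (with 7 as the source of the second partner) and comes back to the route at 10. Ketone 7 is treated with HBr and then ethylene glycol/TsOH to give 2-(2-bromoethyl)-2-(propan-2-yl)-1,3-dioxolane F1. Magnesium in THF below 30 °C converts it into {2-[2-(propan-2-yl)-1,3-dioxolan-2-yl]ethyl}magnesium bromide F2. This adds 1,4 to enal 6 (CuBr·SMe2 10 mol%, Me3SiCl, THF, −78 °C, acidic work-up; addition anti to the C10 silyloxy group, reinforced by a chiral phosphoramidite ligand if needed) to give (3S,4R)-4-{[tert-butyl(dimethyl)silyl]oxy}-3-methyl-3-{2-[2-(propan-2-yl)-1,3-dioxolan-2-yl]ethyl}hex-5-enal F3. Pinnick oxidation (NaClO2, NaH2PO4, 2-methylbut-2-ene, tBuOH/H2O) gives (3S,4R)-4-{[tert-butyl(dimethyl)silyl]oxy}-3-methyl-3-{2-[2-(propan-2-yl)-1,3-dioxolan-2-yl]ethyl}hex-5-enoic acid F4. PPTS in wet acetone frees (3S)-3-[(1R)-1-{[tert-butyl(dimethyl)silyl]oxy}prop-2-en-1-yl]-3,7-dimethyl-6-oxooctanoic acid F5. A nucleophile-catalysed aldol-lactonisation of this keto acid (2-bromo-1-propylpyridinium triflate, iPr2NEt, 4-pyrrolidinopyridine, CH2Cl2, rt) closes the cyclopentane and the β-lactone together to give 10.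

Step 8 (ring-closing metathesis). The vinyl group sits between a bulky silyl ether and a quaternary carbon, and the partner alkene is 1,1-disubstituted, so catalyst loading may stall. The fallback changes the substrate and the order of events; it sets out from 13 and comes back at 16. The silyl group is removed first (HF·pyridine, THF, 0 °C → rt) to give 1-{(1R,2S,5R)-5-hydroxy-2-[(1R)-1-hydroxyprop-2-en-1-yl]-2-methyl-5-(propan-2-yl)cyclopentyl}-3-methylbut-3-en-1-one F6. Its free allylic hydroxyl assists ruthenium loading, and ring closure (same catalyst, benzoquinone, CH2Cl2, 40 °C) gives (1S,4R,5R,10R)-4,10-dihydroxydauc-8-en-6-one F7. The directed reduction of step 9 (Me4NBH(OAc)3 alone, MeCN/AcOH, −30 °C) then delivers 16.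

Step 10 (double angeloylation). The neopentylic C10 hydroxyl may stop at monoester 18, or forcing conditions may give tiglate (E) contamination. The fallback builds the Z-alkenes on the molecule instead of bringing them in; it sets out from 16 and comes back at 19. LiOH hydrolysis of the commercial methyl ester gives 2-[bis(2,2,2-trifluoroethoxy)phosphoryl]propanoic acid F8. Steglich esterification of 16 with it (DCC, DMAP, CH2Cl2; a saturated acid, so DMAP is harmless) gives (1S,4R,5S,6S,10R)-4-hydroxydauc-8-ene-6,10-diyl bis{2-[bis(2,2,2-trifluoroethoxy)phosphoryl]propanoate} F9, epimeric at the two phosphonate-bearing carbons. A double Still–Gennari olefination with acetaldehyde (KN(SiMe3)2 in excess, 18-crown-6, THF, −78 °C) then forms both (Z)-2-methylbut-2-enoates and gives 19.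

**Further compounds**
F1 | step 5 | 2-(2-bromoethyl)-2-(propan-2-yl)-1,3-dioxolane | BrCCC1(C(C)C)OCCO1
F2 | step 5 | {2-[2-(propan-2-yl)-1,3-dioxolan-2-yl]ethyl}magnesium bromide | Br[Mg]CCC1(C(C)C)OCCO1
F3 | step 5 | (3S,4R)-4-{[tert-butyl(dimethyl)silyl]oxy}-3-methyl-3-{2-[2-(propan-2-yl)-1,3-dioxolan-2-yl]ethyl}hex-5-enal | O=CC[C@](C)(CCC1(C(C)C)OCCO1)[C@H](O[Si](C)(C)C(C)(C)C)C=C
F4 | step 5 | (3S,4R)-4-{[tert-butyl(dimethyl)silyl]oxy}-3-methyl-3-{2-[2-(propan-2-yl)-1,3-dioxolan-2-yl]ethyl}hex-5-enoic acid | OC(=O)C[C@](C)(CCC1(C(C)C)OCCO1)[C@H](O[Si](C)(C)C(C)(C)C)C=C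
F5 | step 5 | (3S)-3-[(1R)-1-{[tert-butyl(dimethyl)silyl]oxy}prop-2-en-1-yl]-3,7-dimethyl-6-oxooctanoic acid | OC(=O)C[C@](C)(CCC(=O)C(C)C)[C@H](O[Si](C)(C)C(C)(C)C)C=C
F6 | step 8 | 1-{(1R,2S,5R)-5-hydroxy-2-[(1R)-1-hydroxyprop-2-en-1-yl]-2-methyl-5-(propan-2-yl)cyclopentyl}-3-methylbut-3-en-1-one | C=C[C@@H](O)[C@@]1(C)CC[C@@](O)(C(C)C)[C@@H]1C(=O)CC(C)=C
F7 | step 8 | (1S,4R,5R,10R)-4,10-dihydroxydauc-8-en-6-one | O=C1CC(C)=C[C@@H](O)[C@@]2(C)CC[C@@](O)(C(C)C)[C@H]12
F8 | step 10 | 2-[bis(2,2,2-trifluoroethoxy)phosphoryl]propanoic acid | CC(C(=O)O)P(=O)(OCC(F)(F)F)OCC(F)(F)F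
F9 | step 10 | (1S,4R,5S,6S,10R)-4-hydroxydauc-8-ene-6,10-diyl bis{2-[bis(2,2,2-trifluoroethoxy)phosphoryl]propanoate} | CC(P(=O)(OCC(F)(F)F)OCC(F)(F)F)C(=O)O[C@H]1CC(C)=C[C@@H](OC(=O)C(C)P(=O)(OCC(F)(F)F)OCC(F)(F)F)[C@@]2(C)CC[C@@](O)(C(C)C)[C@H]12
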